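**Retrosynthetic overview**
- Last step: hydrogenolysis of two aryl benzyl ethers; the free acid and both acetates are already in place.
- Key disconnection: the aryl C6–C1' bond, made by carboxylate-directed, palladium-catalysed ortho C–H alkylation of 2,4-bis(benzyloxy)benzoic acid with an enantiopure β-acetoxy primary iodide (new reaction), so the C2' oxygen arrives acetylated and no lactone forms.
- Aryl fragment: resorcinol, Kolbe–Schmitt carboxylation, perbenzylation, saponification.
- C13 iodide: cross-metathesis of two chiral-pool alkenes ((R)-propylene oxide sets C12', (R)-epichlorohydrin sets C2'), then hydrogenation, iodide opening of the epoxide and bis-acetylation.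
- Rings: the benzene ring is bought as resorcinol; the only ring made is the side-chain oxirane (step 5), opened again in step 8.

Assumption: the target is (2'R,12'R) as read from the SMILES (side chain numbered from the benzylic carbon), and two stages run in one flask count as one step.

**Route**

Step 1
Reactants: 1 resorcinol
Product: 2 2,4-dihydroxybenzoic acid
Conditions: KHCO3 (5.5 equiv), H2O, 95 °C, 4 h, then reflux under a CO2 stream, 30 min; conc. HCl
Reagents that add atoms: potassium hydrogen carbonate, [K+].OC([O-])=O, under carbon dioxide, O=C=O (source of the carboxyl group)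
Why: Kolbe–Schmitt carboxylation, in which the electron-rich resorcinol monoanion is C-carboxylated ortho to one hydroxyl and para to the other to give the 2,4-dihydroxy acid as the main, crystallisable product; no stereocentre.

Step 2
Reactants: 2 2,4-dihydroxybenzoic acid
Product: 3 benzyl 2,4-bis(benzyloxy)benzoate
Conditions: BnBr (3.5 equiv), K2CO3 (4 equiv), DMF, 70 °C, 12 h
Reagents that add atoms: benzyl bromide, BrCc1ccccc1
Why: Williamson alkylation of the carboxylate and both phenoxides; excess BnBr in warm DMF also benzylates the hydrogen-bonded ortho hydroxyl.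

Step 3
Reactants: 3 benzyl 2,4-bis(benzyloxy)benzoate
Product: 4 2,4-bis(benzyloxy)benzoic acid
Conditions: NaOH (2 M aq, 3 equiv), THF/MeOH, 65 °C; then HCl (aq)
Reagents that add atoms: sodium hydroxide, [Na+].[OH-]
Why: Saponification of the benzyl ester frees the directing carboxylic acid, while aryl benzyl ethers are inert to hydroxide.

Step 4
Reactants: 5 6-bromohex-1-ene; 6 (R)-propylene oxide [(2R)-2-methyloxirane]
Product: 8 (2R)-non-8-en-2-ol, via hex-5-en-1-ylmagnesium bromide 7 (not isolated)
Conditions: Mg, THF, rt to 40 °C; then CuI (copper iodide, 10 mol%), 6, −30 to 0 °C; NH4Cl (aq)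
Reagents that add atoms: none
Why: Grignard formation followed by copper-catalysed SN2 opening of the epoxide at its CH2 terminus; the C–O bond at the stereocentre is not touched, so the (R) centre of 6 becomes C12' unchanged.

Step 5
Reactants: 9 (R)-epichlorohydrin [(2R)-2-(chloromethyl)oxirane]; 10 allylmagnesium chloride (2 M in THF)
Product: 12 (2R)-2-(but-3-en-1-yl)oxirane, via (2R)-1-chlorohex-5-en-2-ol 11 (not isolated)
Conditions: THF, −20 °C, 2 h; then NaOH (6 M aq) added to the same flask, 40 °C, 3 h; distillation
Reagents that add atoms: none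
Why: Grignard opening of the oxirane at its unsubstituted carbon, then intramolecular Williamson closure by displacement of the primary chloride; the stereocentre is never a reacting centre and stays (R), becoming C2'.

Step 6
Reactants: 8 (2R)-non-8-en-2-ol (1 equiv); 12 (2R)-2-(but-3-en-1-yl)oxirane (3 equiv)
Product: 13 (2R,8E)-11-[(2R)-oxiran-2-yl]undec-8-en-2-ol (E/Z mixture, E major, used as such)
Conditions: second-generation Grubbs catalyst RuCl2(=CHPh)(H2IMes)(PCy3) (5 mol%), CH2Cl2, 40 °C, argon sweep
Reagents that add atoms: none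
Why: Olefin cross-metathesis of two unhindered terminal alkenes, driven by loss of ethene and by the excess of the cheaper partner 12; the epoxide and free alcohol are tolerated and the E/Z ratio is irrelevant because the alkene is hydrogenated next.

Step 7
Reactants: 13 (2R,8E)-11-[(2R)-oxiran-2-yl]undec-8-en-2-ol
Product: 14 (2R)-11-[(2R)-oxiran-2-yl]undecan-2-ol
Conditions: H2 (3 atm), RhCl(PPh3)3 (5 mol%), benzene/EtOH 1:1, rt
Reagents that add atoms: none
Why: Homogeneous hydrogenation saturates the disubstituted alkene without hydrogenolysis of the terminal epoxide, which heterogeneous palladium can open.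

Step 8
Reactants: 14 (2R)-11-[(2R)-oxiran-2-yl]undecan-2-ol
Product: 15 (2R,12R)-1-iodotridecane-2,12-diol
Conditions: LiI (1.5 equiv), AcOH (2 equiv), THF, 0 °C to rt
Reagents that add atoms: lithium iodide, [Li+].[I-]
Why: Acid-assisted SN2 opening of the terminal epoxide by iodide at the CH2 carbon (halohydrin formation), regioselective for steric reasons and leaving the C2 stereocentre untouched.

Step 9
Reactants: 15 (2R,12R)-1-iodotridecane-2,12-diol
Product: 16 (2R,12R)-1-iodotridecane-2,12-diyl diacetate
Conditions: Ac2O (3 equiv), pyridine (4 equiv), DMAP (5 mol%), CH2Cl2, 0 °C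
Reagents that add atoms: acetic anhydride, CC(=O)OC(C)=O
Why: DMAP-catalysed acylation of both secondary alcohols with retention; the weak base and low temperature do not re-close the iodohydrin to the epoxide.

Step 10
Reactants: 4 2,4-bis(benzyloxy)benzoic acid (1.0 equiv); 16 (2R,12R)-1-iodotridecane-2,12-diyl diacetate (1.3 equiv)
Product: 17 2,4-bis(benzyloxy)-6-[(2R,12R)-2,12-diacetoxytridecyl]benzoic acid
Conditions: Pd(OAc)2 (10 mol%), N-acetyl-L-tert-leucine (20 mol%), K2HPO4 (2.5 equiv), HFIP (1,1,1,3,3,3-hexafluoropropan-2-ol), 70 °C, 24 h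
Reagents that add atoms: none
Why: Proposed new method: a carboxylate-directed ortho C–H alkylation with a β-acetoxy primary iodide as electrophile, in which the potassium carboxylate of 4 and the mono-protected amino acid ligand let divalent palladium cleave the only ortho C–H bond (C6) by concerted metalation–deprotonation, and the aryl–palladium bond is then alkylated at the CH2–I carbon either by SN2-type oxidative addition to a tetravalent palladium alkyl and C(sp2)–C(sp3) reductive elimination or by attack on the 1,3-dioxolan-2-ylium ion that the neighbouring acetate forms in the ionising solvent; because the C2' oxygen is already acetylated no alkoxide forms and the usual lactonisation is shut off, and because C2' is never a reacting centre (an acetoxonium detour makes and breaks only the C1'–O bond) both (R) centres are carried through; the closest known reactions are the palladium diacetate-catalysed ortho-alkylations of benzoic acids with simple alkyl halides and with terminal epoxides, the latter ending in the dihydroisocoumarin.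

Step 11
Reactants: 17 2,4-bis(benzyloxy)-6-[(2R,12R)-2,12-diacetoxytridecyl]benzoic acid
Product: 18 2-[(2R,12R)-2,12-diacetoxytridecyl]-4,6-dihydroxybenzoic acid (CNP0203944.4)
Conditions: H2 (1 atm), 10% Pd/C, EtOAc, rt
Reagents that add atoms: none
Why: Catalytic hydrogenolysis cleaves the two aryl benzyl ethers under neutral conditions at room temperature, leaving the secondary acetates, the carboxylic acid and both stereocentres untouched.

**Compound list**
1 | resorcinol | Oc1cccc(O)c1 | starting material
2 | 2,4-dihydroxybenzoic acid | OC(=O)c1ccc(O)cc1O | intermediate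
3 | benzyl 2,4-bis(benzyloxy)benzoate | O=C(OCc1ccccc1)c1ccc(OCc2ccccc2)cc1OCc1ccccc1 | intermediate
4 | 2,4-bis(benzyloxy)benzoic acid | OC(=O)c1ccc(OCc2ccccc2)cc1OCc1ccccc1 | intermediate
5 | 6-bromohex-1-ene | C=CCCCCBr | starting material
6 | (R)-propylene oxide [(2R)-2-methyloxirane] | C[C@@H]1CO1 | starting material
7 | hex-5-en-1-ylmagnesium bromide | C=CCCCC[Mg]Br | intermediate
8 | (2R)-non-8-en-2-ol | C[C@@H](O)CCCCCC=C | intermediate
9 | (R)-epichlorohydrin [(2R)-2-(chloromethyl)oxirane] | ClC[C@H]1CO1 | starting material
10 | allylmagnesium chloride | C=CC[Mg]Cl | starting material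
11 | (2R)-1-chlorohex-5-en-2-ol | C=CCC[C@@H](O)CCl | intermediate
12 | (2R)-2-(but-3-en-1-yl)oxirane | C=CCC[C@@H]1CO1 | intermediate
13 | (2R,8E)-11-[(2R)-oxiran-2-yl]undec-8-en-2-ol | C[C@@H](O)CCCCC/C=C/CC[C@@H]1CO1 | intermediate
14 | (2R)-11-[(2R)-oxiran-2-yl]undecan-2-ol | C[C@@H](O)CCCCCCCCC[C@@H]1CO1 | intermediate
15 | (2R,12R)-1-iodotridecane-2,12-diol | C[C@@H](O)CCCCCCCCC[C@@H](O)CI | intermediate
16 | (2R,12R)-1-iodotridecane-2,12-diyl diacetate | CC(=O)O[C@@H](CI)CCCCCCCCC[C@@H](C)OC(C)=O | intermediate
17 | 2,4-bis(benzyloxy)-6-[(2R,12R)-2,12-diacetoxytridecyl]benzoic acid | CC(=O)O[C@H](CCCCCCCCC[C@@H](C)OC(C)=O)Cc1cc(OCc2ccccc2)cc(OCc2ccccc2)c1C(=O)O | intermediate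
18 | 2-[(2R,12R)-2,12-diacetoxytridecyl]-4,6-dihydroxybenzoic acid | CC(=O)O[C@H](CCCCCCCCC[C@@H](C)OC(C)=O)Cc1cc(O)cc(O)c1C(=O)O | target

**Step count**
Total step count: 11.
Longest linear sequence: 7 steps (step 4 or step 5, then steps 6, 7, 8, 9, 10 and 11). The aryl branch (steps 1–3) joins at step 10.

**Steps most likely to fail and their fallbacks**

Step 10 (the proposed new C–H alkylation). It may lose to O-alkylation of the carboxylate, to β-acetoxy elimination from the palladium alkyl, or to protodecarboxylation of the electron-rich acid. The fallback uses known chemistry, sets out from 4 and 14 and comes back at 18. Acid 4 and epoxy alcohol 14 are joined by the known palladium diacetate/mono-protected amino acid-catalysed ortho C–H alkylation of benzoic acids with terminal epoxides [Pd(OAc)2 (5 mol%), N-acetyl-L-tert-leucine (10 mol%), KOAc (1 equiv), HFIP, 75 °C]. Opening at the oxirane CH2 and lactonisation give (3R)-6,8-bis(benzyloxy)-3-[(10R)-10-hydroxyundecyl]-3,4-dihydro-1H-isochromen-1-one F1 with C2' intact. KOH (aq) in THF/MeOH at 50 °C opens the lactone; after evaporation, BnBr in DMF at rt traps the carboxylate as benzyl 2,4-bis(benzyloxy)-6-[(2R,12R)-2,12-dihydroxytridecyl]benzoate F2, which is used at once to avoid relactonisation. Ac2O, pyridine and DMAP give benzyl 2,4-bis(benzyloxy)-6-[(2R,12R)-2,12-diacetoxytridecyl]benzoate F3. Hydrogenolysis under the conditions of step 11 removes all three benzyl groups and gives 18.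

Step 6 (cross-metathesis). It may give mainly homodimers or a poorly separable mixture. The fallback builds the chain by acetylide–epoxide openings, sets out from 6 and 9 and comes back at 14. Hepta-1,6-diyne (C#CCCCC#C, commercial, 3 equiv) is mono-lithiated (n-BuLi, THF, −78 °C) and opens 6 in the presence of BF3·OEt2 to give (2R)-deca-4,9-diyn-2-ol F4. Its dianion (n-BuLi, 2.1 equiv; BF3·OEt2) opens 9 at the oxirane CH2 to give (2R,12R)-1-chlorotrideca-4,9-diyne-2,12-diol F5. H2 over Pd/C in EtOAc saturates both alkynes to (2R,12R)-1-chlorotridecane-2,12-diol F6, and NaOH (aq) in THF closes the oxirane to give 14.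

Step 7 (alkene hydrogenation beside the epoxide). It may be sluggish on the internal alkene or may open the epoxide. The fallback opens the epoxide first and reduces the alkene without a metal; it sets out from 13 and comes back at 16. LiI/AcOH in THF converts 13 into (2R,5E,12R)-1-iodotridec-5-ene-2,12-diol F7. Ac2O, pyridine and DMAP give (2R,5E,12R)-1-iodotridec-5-ene-2,12-diyl diacetate F8. Diimide (potassium azodicarboxylate, AcOH, MeOH, 0 °C to rt) reduces the isolated alkene and leaves the C–I bond and the acetates alone, giving 16.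

**Further compounds**
F1 | step 10 | (3R)-6,8-bis(benzyloxy)-3-[(10R)-10-hydroxyundecyl]-3,4-dihydro-1H-isochromen-1-one | C[C@@H](O)CCCCCCCCC[C@@H]1Cc2cc(OCc3ccccc3)cc(OCc3ccccc3)c2C(=O)O1
F2 | step 10 | benzyl 2,4-bis(benzyloxy)-6-[(2R,12R)-2,12-dihydroxytridecyl]benzoate | C[C@@H](O)CCCCCCCCC[C@@H](O)Cc1cc(OCc2ccccc2)cc(OCc2ccccc2)c1C(=O)OCc1ccccc1
F3 | step 10 | benzyl 2,4-bis(benzyloxy)-6-[(2R,12R)-2,12-diacetoxytridecyl]benzoate | CC(=O)O[C@H](CCCCCCCCC[C@@H](C)OC(C)=O)Cc1cc(OCc2ccccc2)cc(OCc2ccccc2)c1C(=O)OCc1ccccc1
F4 | step 6 | (2R)-deca-4,9-diyn-2-ol | C[C@@H](O)CC#CCCCC#C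
F5 | step 6 | (2R,12R)-1-chlorotrideca-4,9-diyne-2,12-diol | C[C@@H](O)CC#CCCCC#CC[C@@H](O)CCl
F6 | step 6 | (2R,12R)-1-chlorotridecane-2,12-diol | C[C@@H](O)CCCCCCCCC[C@@H](O)CCl
F7 | step 7 | (2R,5E,12R)-1-iodotridec-5-ene-2,12-diol | C[C@@H](O)CCCCC/C=C/CC[C@@H](O)CI
F8 | step 7 | (2R,5E,12R)-1-iodotridec-5-ene-2,12-diyl diacetate | CC(=O)O[C@@H](CI)CC/C=C/CCCCC[C@@H](C)OC(C)=O
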